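## Structural features

The target 14 is a cyclohex-3-ene in which the ring carbons C5, C6, C1 and C2 form an unbroken run of four oxygen-bearing stereocentres. The run is closed on the other side by the cis alkene C3=C4, so both ring benzoates (C2, C5) are allylic. C1 is a fully substituted carbinol that also carries the exocyclic C7H2 benzoate, and its neighbour C6 bears the only other free hydroxyl. The C1 hydroxyl, the C6 hydroxyl and the C2 benzoate lie on one face of the ring; the C5 benzoate and the C7 arm lie on the other (1S,2R,5R,6S). Three benzoates beside two free hydroxyls invite acyl migration, and the allylic C–O bonds can ionise or undergo allylic displacement, so the closing steps must be mild. The real difficulty is the quaternary C1 centre wedged between two secondary carbinols, together with the need to tell five oxygens apart (three acylated, two free). The chain C7–C1–C6–C5, with oxygen on C1 and C6, is the carbon skeleton of tartaric acid. The plan uses this: with the C1/C6 diol held as a dioxolane whose two arms are cis, the allylic carbinol C5 is formed by closing the C4–C5 bond from a Z-iodoalkene (C3=C4) onto a C5 aldehyde.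

## Logic of the disconnections

14 to 13: the two free O–H groups at C1 and C6 are replaced by the two C–O bonds of an isopropylidene bridge. A cis-fused five-membered acetal is the one mask that singles out exactly this cis pair, and it is already present in the chiral-pool material. The gain is that five oxygens reduce to three equivalent acylations. The demand is an acetal hydrolysis that leaves three benzoates where they are.

13 to 12: the three acyl C–O bonds at C2, C5 and C7 are cut. This removes all ester sensitivity from the earlier intermediates. The forward step must acylate exhaustively, including the hindered C2 hydroxyl, but needs no selectivity.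

12 to 11 to 10: the O–H at C2 is traded for an O–Si bond, and the C7 carbinol is raised to the methyl ester. Both changes lead to 10, which is the direct product of ring closure and carries only groups that the closure tolerates. The forward demands are a hydride that reduces a hindered ester without touching the alkene, and a fluoride cleavage of a hindered silyl ether.

10 to 8 (through 9): the ring bond C4–C5 is cut. It is the only ring bond whose formation creates an allylic carbinol next to an existing oxygenated centre (C6), so the new centre can be steered by its neighbour. The cut opens the carbocycle to a dioxolane with two cis arms. The forward step must close six-membered, keep the Z geometry, spare the ester and give C5–O trans to C6–O.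

8 to 7: the C5 aldehyde is traced to a methyl ester, which restores the tartrate diester. The forward step must pick the ester on the tertiary C6 over the one on the quaternary C1 and stop at the aldehyde.

7 to 6: the O–Si bond at C2 is removed. The silyl ether is needed only because free C2–OH would lactonise onto the cis ester, and an acyl group there could not survive hydride or sit allylic to the alkenylchromium.

6 to 3 and 4 (through 5): the C1–C2 bond is cut. This separates a three-carbon Z-iodoenal from the intact tartrate unit. The forward addition must enter C1 on the face cis to the C6 ester and choose one face of the aldehyde.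

3 to 2 to 1: the aldehyde is traced to the ester, and the C4–I and C3–H bonds to the alkyne. The forward demand is anti addition of HI and preservation of the Z geometry through a partial reduction.

## Other disconnections considered

Alternative 1: The cut removes the C1–O bond and returns the ring to an arene, so that all seven carbons come from salicyl alcohol A2. In the forward step a chiral aryl-lambda3-iodane (trivalent iodine) would activate the phenol of A2, and the benzylic hydroxyl would close onto the ring carbon bearing the CH2 group to give the spiro-oxirane dienone A1. The R enantiomer is required; in it the carbonyl carbon becomes C2 and the diene becomes C3=C4–C5=C6.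
- In favour: the start could hardly be cheaper, one step creates the quaternary C1 with both the C1–O and C7–O bonds, and the oxirane CH2 is a ready site for benzoate to enter as the C7 ester. On step count and atom economy this is the better plan.
- Against: face selection by the reagent on a flat dearomatised intermediate would be the only source of absolute configuration, and a high level cannot be relied on for this intramolecular spiro-epoxidation. A1 is a 2,4-cyclohexadienone that would dimerise by [4+2] cycloaddition unless intercepted at once. Only C1 would be set; C2 (ketone reduction cis to the C1 oxygen) and C5/C6 (trans dioxygenation of C5=C6 with C3=C4 kept) would all depend on relay.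
- Comparison: structurally the alternative keeps the ring and the chosen plan must close it. Mechanistically the chosen plan takes C1 and C6 from the chiral pool and relays only C2 and C5, which is firmer ground. In handling, nothing in the chosen plan is as labile as A1.

Alternative 2: The cut removes the C1–O and C7–O bonds and leads to the exocyclic alkene A4, which already holds both ring benzoates and the free C6 hydroxyl. In the forward step OsO4 with TMEDA (CH2Cl2, −78 °C) would accept a hydrogen bond from the C6 hydroxyl and add to C1=C7 from that face, giving triol A3 with the C1 oxygen cis to the C6 oxygen. Selective benzoylation of the primary hydroxyl would finish the synthesis.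
- In favour: the facial demand at C1 is exactly what a hydroxyl-directed osmylation supplies, and for setting C1 this step is the equal of the enolate addition in the chosen plan, or better. The 1,1-disubstituted alkene is more electron-rich and more open than C3=C4, which is deactivated by two allylic benzoates. Only one step would follow the key step, against four in the chosen plan, so the endgame is better.
- Against: A4 is not a starting material. Its ring, three stereocentres and a methylidene flanked by acyloxy-bearing carbons must be built first. A carbonyl methylenation beside β-acyloxy groups invites elimination, and the free C6 hydroxyl beside the C5 benzoate invites migration. The osmium reagent is stoichiometric, and its diamine-chelated osmate must be cleaved in the presence of migration-prone esters.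
- Comparison: structurally the alternative adds the C1 oxygen late by oxidation, while the chosen plan carries both diol oxygens from the start. Mechanistically both relay from C6 (hydrogen-bond direction against conformational control of an aldehyde) and are about equal. Overall the alternative is probably longer, since the route to A4 must solve the carbocycle and three stereocentres.

Alternative 3: The cut removes the C1–O and C2–O bonds and returns to benzoic acid A6. In the forward step whole cells with benzoate 1,2-dioxygenase (Ralstonia eutropha B9, a blocked mutant) would add both atoms of O2 to the ipso and ortho carbons. The product is diene diol acid A5; its C1 and C2 have the configuration of the target, its carboxyl is C7, and the diene C3=C4–C5=C6 remains.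
- In favour: one operation on a commodity arene would deliver the intact ring with all seven carbons and fix the quaternary C1 and C2 with enzymatic enantiopurity. On ring construction and on control of C1 this is better than the chosen plan. Differentiating the tertiary C1 and secondary C2 hydroxyls for benzoylation would be trivial, and the step count could equal or beat the chosen plan.
- Against: it needs fermentation with a particular strain, and A5 tends to rearomatise under acid. The remaining task is the hard one: C5=C6 must become trans C5–O/C6–O, with C6–O cis to C1–O, while C3=C4 survives. A conjugated diene tends to react at its termini (C3 and C6) with pericyclic and many electrophilic oxidants, and an epoxide across C5–C6 could open with allylic transposition at C3 as well as at C5.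
- Comparison: structurally the alternative sets C1/C2 and leaves C5/C6, whereas the chosen plan sets C1/C6 from tartrate and leaves C2/C5. Mechanistically the chosen plan forms each remaining centre in its own C–C bond-forming step, while the alternative must solve a regiochemical problem on a diene.

Key step: step 6

Remark: commercial solutions of lithium diisopropylamide, iBu2AlH and Bu4NF are assumed. The configurations of 8 and 10 were checked centre by centre against 14 and against 4 (retention at C1) and need no correction.

## Route

Step 1
Reactants: 1 ethyl propiolate
Product: 2 ethyl (2Z)-3-iodoprop-2-enoate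
Conditions: NaI, AcOH, 70 °C
Reagents that add atoms: sodium iodide, [Na+].[I-]
Why: Conjugate addition of iodide to the ynoate followed by protonation of the allenolate on the face away from iodine (net anti hydroiodination) should give the Z-3-iodoacrylate under kinetic control.

Step 2
Reactants: 2 ethyl (2Z)-3-iodoprop-2-enoate
Product: 3 (2Z)-3-iodoprop-2-enal
Conditions: iBu2AlH (1.05 equiv), CH2Cl2, −78 °C; MeOH, then aq. Rochelle salt, 0 °C; dried cold solution used at once
Reagents that add atoms: none
Why: Partial ester reduction: at −78 °C the aluminium hemiacetal from one hydride transfer persists and releases the aldehyde only on work-up; a cold, neutral, dark work-up without concentration should preserve the Z geometry.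

Step 3
Reactants: 3 (2Z)-3-iodoprop-2-enal; 4 dimethyl (4R,5R)-2,2-dimethyl-1,3-dioxolane-4,5-dicarboxylate (dimethyl 2,3-O-isopropylidene-L-tartrate)
Product: 6 dimethyl (4R,5R)-4-[(1R,2Z)-1-hydroxy-3-iodoprop-2-en-1-yl]-2,2-dimethyl-1,3-dioxolane-4,5-dicarboxylate, via lithium ester enolate 5 (not isolated)
Conditions: LiN(iPr)2 (1.0 equiv), THF, −78 °C; then 3 in CH2Cl2, −78 °C; AcOH quench at −78 °C
Reagents that add atoms: none
Why: Mixed aldol addition of a dioxolane ester enolate: 5 is known to take electrophiles on the face cis to the neighbouring C6 ester (net retention, the two esters stay trans), which sets C1 and puts the new arm cis to the C6 carboxyl. A lithium-bridged Zimmerman–Traxler chair with the enolate oxygen tied to the ring oxygen and the iodovinyl group anti to the C1–C7 bond should favour the 2R carbinol, and any C2 epimer is removed by chromatography. The cold quench forestalls retro-aldol, opening of the dioxolane and lactonisation onto the cis ester.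

Step 4
Reactants: 6 dimethyl (4R,5R)-4-[(1R,2Z)-1-hydroxy-3-iodoprop-2-en-1-yl]-2,2-dimethyl-1,3-dioxolane-4,5-dicarboxylate
Product: 7 dimethyl (4S,5R)-4-[(1R,2Z)-1-(tert-butyldimethylsilyloxy)-3-iodoprop-2-en-1-yl]-2,2-dimethyl-1,3-dioxolane-4,5-dicarboxylate
Conditions: TBSOTf, 2,6-lutidine, CH2Cl2, −78 to 0 °C
Reagents that add atoms: tert-butyldimethylsilyl trifluoromethanesulfonate, CC(C)(C)[Si](C)(C)OS(=O)(=O)C(F)(F)F
Why: Silylation of a hindered secondary alcohol with the silyl triflate and a non-nucleophilic base is fast at low temperature, so the C2 hydroxyl has no time to lactonise; the ether withstands hydride and organochromium chemistry and is a poor allylic leaving group.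

Step 5
Reactants: 7 dimethyl (4S,5R)-4-[(1R,2Z)-1-(tert-butyldimethylsilyloxy)-3-iodoprop-2-en-1-yl]-2,2-dimethyl-1,3-dioxolane-4,5-dicarboxylate
Product: 8 methyl (4S,5R)-4-[(1R,2Z)-1-(tert-butyldimethylsilyloxy)-3-iodoprop-2-en-1-yl]-5-formyl-2,2-dimethyl-1,3-dioxolane-4-carboxylate
Conditions: iBu2AlH (1.1 equiv), toluene, −78 °C; MeOH at −78 °C, then aq. Rochelle salt; crude aldehyde used directly
Reagents that add atoms: none
Why: Partial reduction of a methyl ester to the aldehyde through an aluminium hemiacetal that is chelated by the α-oxygen and stable at −78 °C. The C6 ester sits on a tertiary carbon whereas the C7 ester sits on the quaternary C1 beside the bulky silyloxy arm, so one equivalent of hydride should select the C6 ester. A cold non-basic work-up should protect the α-alkoxy aldehyde from epimerisation.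

Step 6
Reactants: 8 methyl (4S,5R)-4-[(1R,2Z)-1-(tert-butyldimethylsilyloxy)-3-iodoprop-2-en-1-yl]-5-formyl-2,2-dimethyl-1,3-dioxolane-4-carboxylate
Product: 10 methyl (3aS,4R,7R,7aS)-4-(tert-butyldimethylsilyloxy)-7-hydroxy-2,2-dimethyl-3a,4,7,7a-tetrahydro-1,3-benzodioxole-3a-carboxylate, via alkenyl-CrCl2 species 9 (not isolated)
Conditions: CrCl2 (6 equiv), NiCl2 (2 mol %), degassed DMSO, 0.01 M, rt; aq. NH4Cl work-up
Reagents that add atoms: none
Why: CrCl2 reduces NiCl2 to zerovalent nickel, which inserts into the C4–I bond with retention of the Z geometry; transmetalation to trivalent chromium gives 9, whose C4–Cr bond adds to the C5 aldehyde. The closest known reaction type is the intramolecular Nozaki–Hiyama–Kishi cyclisation of an iodoalkene aldehyde to a cyclic allylic alcohol. The cyclohexene closes in the 6-exo-trig mode and is preorganised, because the two arms are cis on the dioxolane and the Z alkene turns C4 toward C5. The new centre C5 is controlled by C6: in the coordinating solvent no chelate should form, so the aldehyde should react with its C=O anti to the C6–O bond (dipole-minimised, Cornforth-type alignment), and since the tether allows approach only from the C1 side, the C5 oxygen should end trans to the C6 oxygen (5R). The step needs chemoselectivity for the aldehyde over the methyl ester, which alkenylchromium reagents provide; it needs retention of alkene geometry, which stereoretentive insertion and transmetalation provide; it needs integrity at C6, which the neutral aprotic medium secures; and it needs the allylic C2 oxygen to stay, which the silyl ether secures. High dilution suppresses intermolecular addition and nickel-mediated homocoupling.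

Step 7
Reactants: 10 methyl (3aS,4R,7R,7aS)-4-(tert-butyldimethylsilyloxy)-7-hydroxy-2,2-dimethyl-3a,4,7,7a-tetrahydro-1,3-benzodioxole-3a-carboxylate
Product: 11 (3aS,4R,7R,7aS)-4-(tert-butyldimethylsilyloxy)-3a-(hydroxymethyl)-2,2-dimethyl-3a,4,7,7a-tetrahydro-1,3-benzodioxol-7-ol
Conditions: LiBH4, THF, 0 °C to rt
Reagents that add atoms: none
Why: Borohydride reduction of an α-alkoxy ester to the primary alcohol; LiBH4 leaves the alkene, silyl ether and acetal alone, and any bridged lactone formed between the C5 alkoxide and the C7 ester in step 6 would be reduced to the same diol.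

Step 8
Reactants: 11 (3aS,4R,7R,7aS)-4-(tert-butyldimethylsilyloxy)-3a-(hydroxymethyl)-2,2-dimethyl-3a,4,7,7a-tetrahydro-1,3-benzodioxol-7-ol
Product: 12 (3aR,4R,7R,7aS)-3a-(hydroxymethyl)-2,2-dimethyl-3a,4,7,7a-tetrahydro-1,3-benzodioxole-4,7-diol
Conditions: Bu4NF, THF, 0 °C to rt
Reagents that add atoms: none
Why: Fluoride-induced cleavage of the Si–O bond (desilylation), driven by the strong Si–F bond; no base-sensitive group remains, so the hindered C2 ether can be given time or gentle warming.

Step 9
Reactants: 12 (3aR,4R,7R,7aS)-3a-(hydroxymethyl)-2,2-dimethyl-3a,4,7,7a-tetrahydro-1,3-benzodioxole-4,7-diol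
Product: 13 [(3aR,4R,7R,7aS)-4,7-bis(benzoyloxy)-2,2-dimethyl-3a,4,7,7a-tetrahydro-1,3-benzodioxol-3a-yl]methyl benzoate
Conditions: BzCl (4.5 equiv), pyridine, DMAP (cat.), CH2Cl2, 0 °C to rt
Reagents that add atoms: benzoyl chloride, O=C(Cl)c1ccccc1
Why: DMAP-catalysed acylation through the N-benzoylpyridinium ion of the primary C7 and the two allylic secondary hydroxyls; the oxygens on C1 and C6 are locked in the acetonide, so exhaustive benzoylation needs no selectivity.

Step 10
Reactants: 13 [(3aR,4R,7R,7aS)-4,7-bis(benzoyloxy)-2,2-dimethyl-3a,4,7,7a-tetrahydro-1,3-benzodioxol-3a-yl]methyl benzoate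
Product: 14 [(1S,2R,5R,6S)-2,5-bis(benzoyloxy)-1,6-dihydroxycyclohex-3-en-1-yl]methyl benzoate
Conditions: CF3CO2H/H2O 9:1, 0 °C to rt
Reagents that add atoms: none
Why: Acid-catalysed hydrolysis of the isopropylidene acetal; benzoates withstand cold aqueous trifluoroacetic acid and acyl migration is slow in acid, so the cis C1/C6 diol should be released with the three esters in place and no stereocentre touched.

## Compound list

1 | ethyl propiolate | CCOC(=O)C#C | starting material
2 | ethyl (2Z)-3-iodoprop-2-enoate | CCOC(=O)/C=C\I | intermediate
3 | (2Z)-3-iodoprop-2-enal | O=C/C=C\I | intermediate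
4 | dimethyl (4R,5R)-2,2-dimethyl-1,3-dioxolane-4,5-dicarboxylate | COC(=O)[C@@H]1OC(C)(C)O[C@H]1C(=O)OC | starting material
5 | lithium enolate of 4, methyl (4R)-5-[(lithiooxy)(methoxy)methylidene]-2,2-dimethyl-1,3-dioxolane-4-carboxylate | COC(O[Li])=C1OC(C)(C)O[C@H]1C(=O)OC | intermediate
6 | dimethyl (4R,5R)-4-[(1R,2Z)-1-hydroxy-3-iodoprop-2-en-1-yl]-2,2-dimethyl-1,3-dioxolane-4,5-dicarboxylate | COC(=O)[C@@]1(OC(C)(C)O[C@H]1C(=O)OC)[C@H](O)/C=C\I | intermediate
7 | dimethyl (4S,5R)-4-[(1R,2Z)-1-(tert-butyldimethylsilyloxy)-3-iodoprop-2-en-1-yl]-2,2-dimethyl-1,3-dioxolane-4,5-dicarboxylate | COC(=O)[C@@]1(OC(C)(C)O[C@H]1C(=O)OC)[C@H](O[Si](C)(C)C(C)(C)C)/C=C\I | intermediate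
8 | methyl (4S,5R)-4-[(1R,2Z)-1-(tert-butyldimethylsilyloxy)-3-iodoprop-2-en-1-yl]-5-formyl-2,2-dimethyl-1,3-dioxolane-4-carboxylate | COC(=O)[C@@]1(OC(C)(C)O[C@H]1C=O)[C@H](O[Si](C)(C)C(C)(C)C)/C=C\I | intermediate
9 | alkenyl-CrCl2 species (trivalent chromium on C4 of 8 in place of iodine, Z) | COC(=O)[C@@]1(OC(C)(C)O[C@H]1C=O)[C@H](O[Si](C)(C)C(C)(C)C)/C=C\[Cr](Cl)Cl | intermediate
10 | methyl (3aS,4R,7R,7aS)-4-(tert-butyldimethylsilyloxy)-7-hydroxy-2,2-dimethyl-3a,4,7,7a-tetrahydro-1,3-benzodioxole-3a-carboxylate | COC(=O)[C@@]1(OC(C)(C)O2)[C@H](O[Si](C)(C)C(C)(C)C)C=C[C@@H](O)[C@@H]12 | intermediate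
11 | (3aS,4R,7R,7aS)-4-(tert-butyldimethylsilyloxy)-3a-(hydroxymethyl)-2,2-dimethyl-3a,4,7,7a-tetrahydro-1,3-benzodioxol-7-ol | OC[C@@]1(OC(C)(C)O2)[C@H](O[Si](C)(C)C(C)(C)C)C=C[C@@H](O)[C@@H]12 | intermediate
12 | (3aR,4R,7R,7aS)-3a-(hydroxymethyl)-2,2-dimethyl-3a,4,7,7a-tetrahydro-1,3-benzodioxole-4,7-diol | OC[C@@]1(OC(C)(C)O2)[C@H](O)C=C[C@@H](O)[C@@H]12 | intermediate
13 | [(3aR,4R,7R,7aS)-4,7-bis(benzoyloxy)-2,2-dimethyl-3a,4,7,7a-tetrahydro-1,3-benzodioxol-3a-yl]methyl benzoate | O=C(OC[C@@]1(OC(C)(C)O2)[C@H](OC(=O)c3ccccc3)C=C[C@@H](OC(=O)c3ccccc3)[C@@H]12)c1ccccc1 | intermediate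
14 | [(1S,2R,5R,6S)-2,5-bis(benzoyloxy)-1,6-dihydroxycyclohex-3-en-1-yl]methyl benzoate | O=C(OC[C@@]1(O)[C@H](OC(=O)c2ccccc2)C=C[C@@H](OC(=O)c2ccccc2)[C@@H]1O)c1ccccc1 | target

## Step count and least certain steps

Total step count: 10. Longest linear sequence: 10 steps (1 to 14); 8 steps counted from 4.

Step 6 (key step). The most likely failures are poor facial selectivity at C5, if a chelated aldehyde conformer with C=O syn to the C6 oxygen competes, and protonolysis of the alkenylchromium by adventitious water before closure. Epimerisation of the aldehyde at C6, which would put the two arms trans and stop ring closure, is a further risk. The fallback closes the ring by olefin metathesis and sets C5 in a separate intermolecular step. It sets out from 4. Enolate 5 would be added to acrolein to give the acrolein aldol adduct (C2 allylic alcohol diester) F1. Silylation as in step 4 would give the silyl ether diester F2, and iBu2AlH at −78 °C as in step 5 would give the vinyl aldehyde F3. Vinylmagnesium bromide with MgBr2·OEt2 in CH2Cl2 at −78 °C would then add under chelation control, the magnesium bridging the aldehyde oxygen and the C6 ring oxygen and the nucleophile entering past the C6 hydrogen. This would give the 5R divinyl carbinol F4. Ring-closing metathesis with the second-generation Grubbs catalyst, RuCl2(=CHPh)(PCy3)(H2IMes), in CH2Cl2 at 40 °C would form C3=C4 and return to the route at 10.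

Step 3. The weak points are face selection on the aldehyde (C2), loss of the Z-iodoalkene by base-induced dehydroiodination or isomerisation, and decay of the enolate by opening of the dioxolane if the temperature rises. The fallback sets C2 by reagent control. It sets out from 6, taken as whatever mixture of C2 epimers is obtained. Oxidation with Dess–Martin periodinane (NaHCO3, CH2Cl2, 0 °C) would give the Z-iodovinyl ketone F5. Corey–Bakshi–Shibata reduction with BH3·SMe2 would then be used, choosing the oxazaborolidine enantiomer that treats the fully substituted C1 as the large group (nominally the S catalyst for the 2R alcohol). This returns to the route at 6.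

Step 5. Hydride may attack the wrong ester or run on to the primary alcohol, because both carboxyls are methyl esters and differ only in their steric surroundings. The fallback moves the selection to a saponification and a chemoselective reduction. It sets out from 7. One equivalent of LiOH (THF/H2O, 0 °C) would hydrolyse the less hindered C6 ester to the mono-acid F6. Activation as the mixed anhydride (isobutyl chloroformate, N-methylmorpholine) and NaBH4 reduction would give the C5 primary alcohol F7. Dess–Martin oxidation would return to the route at 8.

Step 2. The Z aldehyde may isomerise to the E isomer through traces of acid or light, or be lost through volatility and polymerisation. The fallback makes the Z-iodoalkene after the C1–C2 bond. It sets out from 4. Enolate 5 would be added to commercial 3-(trimethylsilyl)propynal to give the silylalkyne carbinol F8. N-Iodosuccinimide with catalytic AgNO3 in acetone would exchange silicon for iodine to give the iodoalkyne carbinol F9. Cis reduction with diimide (2-nitrobenzenesulfonyl hydrazide, Et3N) would return to the route at 6.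

Step 10. The risks are benzoyl migration onto the newly freed C1 and C6 hydroxyls, ionisation of an allylic benzoate under acid, and sluggish hydrolysis of an acetal flanked by electron-withdrawing esters. The fallback removes the acetal before any ester is present. It sets out from 12. Aqueous CF3CO2H would give the pentaol F10. Benzoylation with three equivalents of BzCl in pyridine/CH2Cl2 at −40 °C would rely on the reactivity order primary C7, then allylic C2 and C5, then the doubly flanked C6, then the tertiary C1. It returns to the route at 14.

## Further compounds

F1 | step 6 | dimethyl (4R,5R)-4-[(1R)-1-hydroxyprop-2-en-1-yl]-2,2-dimethyl-1,3-dioxolane-4,5-dicarboxylate | COC(=O)[C@@]1(OC(C)(C)O[C@H]1C(=O)OC)[C@H](O)C=C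
F2 | step 6 | dimethyl (4S,5R)-4-[(1R)-1-(tert-butyldimethylsilyloxy)prop-2-en-1-yl]-2,2-dimethyl-1,3-dioxolane-4,5-dicarboxylate | COC(=O)[C@@]1(OC(C)(C)O[C@H]1C(=O)OC)[C@H](O[Si](C)(C)C(C)(C)C)C=C
F3 | step 6 | methyl (4S,5R)-4-[(1R)-1-(tert-butyldimethylsilyloxy)prop-2-en-1-yl]-5-formyl-2,2-dimethyl-1,3-dioxolane-4-carboxylate | COC(=O)[C@@]1(OC(C)(C)O[C@H]1C=O)[C@H](O[Si](C)(C)C(C)(C)C)C=C
F4 | step 6 | methyl (4S,5S)-4-[(1R)-1-(tert-butyldimethylsilyloxy)prop-2-en-1-yl]-5-[(1R)-1-hydroxyprop-2-en-1-yl]-2,2-dimethyl-1,3-dioxolane-4-carboxylate | COC(=O)[C@@]1(OC(C)(C)O[C@H]1[C@H](O)C=C)[C@H](O[Si](C)(C)C(C)(C)C)C=C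
F5 | step 3 | dimethyl (4S,5R)-4-[(2Z)-3-iodoprop-2-enoyl]-2,2-dimethyl-1,3-dioxolane-4,5-dicarboxylate | COC(=O)[C@@]1(OC(C)(C)O[C@H]1C(=O)OC)C(=O)/C=C\I
F6 | step 5 | (4R,5S)-5-[(1R,2Z)-1-(tert-butyldimethylsilyloxy)-3-iodoprop-2-en-1-yl]-5-(methoxycarbonyl)-2,2-dimethyl-1,3-dioxolane-4-carboxylic acid | COC(=O)[C@@]1(OC(C)(C)O[C@H]1C(=O)O)[C@H](O[Si](C)(C)C(C)(C)C)/C=C\I
F7 | step 5 | methyl (4S,5S)-4-[(1R,2Z)-1-(tert-butyldimethylsilyloxy)-3-iodoprop-2-en-1-yl]-5-(hydroxymethyl)-2,2-dimethyl-1,3-dioxolane-4-carboxylate | COC(=O)[C@@]1(OC(C)(C)O[C@H]1CO)[C@H](O[Si](C)(C)C(C)(C)C)/C=C\I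
F8 | step 2 | dimethyl (4R,5R)-4-[(1R)-1-hydroxy-3-(trimethylsilyl)prop-2-yn-1-yl]-2,2-dimethyl-1,3-dioxolane-4,5-dicarboxylate | COC(=O)[C@@]1(OC(C)(C)O[C@H]1C(=O)OC)[C@H](O)C#C[Si](C)(C)C
F9 | step 2 | dimethyl (4R,5R)-4-[(1R)-1-hydroxy-3-iodoprop-2-yn-1-yl]-2,2-dimethyl-1,3-dioxolane-4,5-dicarboxylate | COC(=O)[C@@]1(OC(C)(C)O[C@H]1C(=O)OC)[C@H](O)C#CI
F10 | step 10 | (1R,2R,5R,6S)-1-(hydroxymethyl)cyclohex-3-ene-1,2,5,6-tetrol | OC[C@@]1(O)[C@H](O)C=C[C@@H](O)[C@@H]1O
A1 | alternative 1 | (R)-1-oxaspiro[2.5]octa-5,7-dien-4-one | C1O[C@@]12C(=O)C=CC=C2
A2 | alternative 1 | 2-(hydroxymethyl)phenol (salicyl alcohol) | OCc1ccccc1O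
A3 | alternative 2 | (1S,2R,5R,6S)-1,6-dihydroxy-1-(hydroxymethyl)cyclohex-3-ene-2,5-diyl dibenzoate | OC[C@@]1(O)[C@H](OC(=O)c2ccccc2)C=C[C@@H](OC(=O)c2ccccc2)[C@@H]1O
A4 | alternative 2 | (1R,4R,5R)-5-hydroxy-6-methylidenecyclohex-2-ene-1,4-diyl dibenzoate | C=C1[C@H](OC(=O)c2ccccc2)C=C[C@@H](OC(=O)c2ccccc2)[C@@H]1O
A5 | alternative 3 | (1S,2R)-1,2-dihydroxycyclohexa-3,5-diene-1-carboxylic acid | OC(=O)[C@@]1(O)[C@H](O)C=CC=C1
A6 | alternative 3 | benzoic acid | OC(=O)c1ccccc1
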